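**Plan**

1. Ring numbering: C1 (C=O), C2 (carries C7H2OH), C3 (=CH), C4 (O-angelate), C5 (isopropyl), C6 (O-epoxyangelate). The feature used is the array O7–C7–C2=C3–C4–O4. The exocyclic carbon C7 and the ring carbon C4 both carry oxygen and flank the ring alkene C2=C3 in a 1,4-relationship, which is the imprint of two oxygen nucleophiles added oxidatively across the semicyclic diene C7=C2–C3=C4.
2. Retrosynthetic cuts, in order: O7–Si; acyl–O6 (epoxyangelate); C6–O6; C1=O; acyl–O4 (angelate); C7–O7 and C4–O4 together; C2=C7; C3=C4 and C5–C6.
3. Forward: a Michael addition joins C5–C6, and an aldol condensation closes the only carbocycle at C3=C4. Methylenation then gives (R)-β-phellandrene, and palladium-catalysed diacetoxylation installs O7 and O4. Ester exchange, C1 oxidation, C6 hydroxylation, acylation with a separately made epoxy acid and desilylation finish the target.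
4. Stereochemistry: C5 comes from an (R)-diarylprolinol ether catalyst. C4 is relayed from C5 (palladium anti to isopropyl, acetate anti to palladium). C6 is relayed from C5 and C4 (the enolate is oxidised on its free face). C2′ and C3′ come from a Katsuki–Sharpless epoxidation with L-(+)-diethyl tartrate, and the Z-alkene is bought with angelic acid.

Key step: step 4

Assumption: the SMILES is read as 4R,5R,6S (O4 cis and O6 trans to isopropyl) with a 2′R,3′R cis-epoxide; minor enantiomers left by the two catalytic asymmetric steps become diastereomers at the coupling stage and are expected to be removable there by chromatography.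

**Route**

Step 1
Reactants: 1 isovaleraldehyde; 2 methyl vinyl ketone
Product: 3 (2R)-2-isopropyl-5-oxohexanal
Conditions: (R)-2-[methoxy(diphenyl)methyl]pyrrolidine (5 mol %), ethyl 3,4-dihydroxybenzoate (20 mol %), neat, 4 °C
Reagents that add atoms: none
Why: Enamine-catalysed asymmetric Michael addition: the E-enamine of 1 exposes only the face remote from the CPh2OMe group to the hydrogen-bond-activated enone, which forms C5–C6 and should set C5 as R.

Step 2
Reactants: 3 (2R)-2-isopropyl-5-oxohexanal
Product: 5 (R)-cryptone [(4R)-4-isopropylcyclohex-2-en-1-one], via aldol adduct 4 (not isolated)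
Conditions: KOH (aq, dilute), nBu4NOH (cat.), Et2O–THF–H2O, reflux
Reagents that add atoms: none
Why: Intramolecular aldol condensation (6-enolendo-exo-trig addition of the methyl-ketone enolate to the aldehyde, then E1cB loss of water from 4) closes the carbocycle at C3=C4, and the dilute biphasic base is chosen so that cyclisation outruns epimerisation of the aldehyde α-carbon C5.

Step 3
Reactants: 5 (R)-cryptone; 6 methyltriphenylphosphonium bromide
Product: 8 (R)-β-phellandrene [(6R)-6-isopropyl-3-methylidenecyclohex-1-ene], via methylenetriphenylphosphorane 7 (not isolated)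
Conditions: 6, KOtBu (0.95 equiv relative to 6), THF, 0 °C; then 5, −78 → 0 °C
Reagents that add atoms: none
Why: Wittig methylenation attacks the enone carbonyl in the 1,2-mode and gives the s-trans semicyclic diene, while the slight deficit of base and the low temperature avoid the γ-deprotonation that would racemise C5.

Step 4
Reactants: 8 (R)-β-phellandrene; 9 acetic acid (reactant and solvent)
Product: 11 [(3S,4R)-3-acetoxy-4-isopropylcyclohex-1-en-1-yl]methyl acetate (4,7-diacetate; O4 cis to isopropyl), via (η3-allyl)PdCl complex 10 (not isolated)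
Conditions: Pd(OAc)2 (5 mol %), p-benzoquinone (1.5 equiv), LiOAc·2H2O (3 equiv), LiCl (0.2 equiv), AcOH, 25 °C
Reagents that add atoms: acetic acid 9, CC(=O)O (two equivalents, in exchange with lithium acetate, [Li+].CC(=O)[O-]); palladium diacetate, CC(=O)[O-].CC(=O)[O-].[Pd+2], and lithium chloride, [Li+].[Cl-] (their Pd and Cl appear only in intermediate 10)
Why: Divalent palladium binds the exocyclic C7=C2 bond of the s-trans-locked diene on the ring face opposite the C5 isopropyl group, and acetate adds from solution to the unhindered terminus C7 (anti acetoxypalladation), giving complex 10 over C2–C3–C4 with the metal trans to isopropyl. Chloride fills the coordination site from which a bound acetate could migrate, so the second acetate also comes from solution, anti to palladium and hence on the isopropyl face of C4; this sets the one new stereocentre (C4, O4 cis to isopropyl) under control of C5. p-Benzoquinone acts as a π-acid ligand that triggers this attack and then takes up two electrons, returning zerovalent palladium to the divalent state. The reaction type is the known palladium/benzoquinone 1,4-diacyloxylation of conjugated dienes with its chloride-dependent stereochemical switch, and no ring is closed. The required 1,4- over 1,2-mode is secured by the substrate, because the competing allyl terminus C2 is fully substituted while C4 is secondary, and a first attack at C4 instead of C7 would converge on the same product. The transoid diene geometry excludes Diels–Alder addition to the quinone, and the acetate buffer at 25 °C holds back acid isomerisation and dehydrogenation to p-cymene derivatives.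

Step 5
Reactants: 11 cis-4,7-diacetate
Product: 12 (1S,6R)-3-(hydroxymethyl)-6-isopropylcyclohex-2-en-1-ol (cis-diol)
Conditions: K2CO3 (0.2 equiv), MeOH, 0 °C → rt
Reagents that add atoms: none
Why: Carbonate-catalysed transesterification with methanol removes both acetyl groups by acyl–oxygen cleavage, so the C4–O bond and the cis relationship are untouched.

Step 6
Reactants: 12 cis-diol
Product: 13 (1S,6R)-3-[(tert-butyldimethylsilyloxy)methyl]-6-isopropylcyclohex-2-en-1-ol
Conditions: TBSCl (1.05 equiv), imidazole, CH2Cl2, −20 → 0 °C
Reagents that add atoms: tert-butyldimethylsilyl chloride, CC(C)(C)[Si](C)(C)Cl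
Why: Chemoselective silylation, in which the unhindered primary allylic hydroxyl reacts far faster with the bulky chlorosilane than the secondary hydroxyl flanked by the cis isopropyl group.

Step 7
Reactants: 13 silyl ether alcohol; 14 angelic acid
Product: 16 (1S,6R)-3-[(tert-butyldimethylsilyloxy)methyl]-6-isopropylcyclohex-2-en-1-yl (Z)-2-methylbut-2-enoate, via angelic 2,4,6-trichlorobenzoic anhydride 15 (not isolated)
Conditions: 14, 2,4,6-Cl3C6H2COCl, Et3N, toluene, rt; then 13, 80 °C (no DMAP)
Reagents that add atoms: 2,4,6-trichlorobenzoyl chloride, O=C(Cl)c1c(Cl)cc(Cl)cc1Cl (its atoms appear only in intermediate 15)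
Why: Yamaguchi-type mixed-anhydride acylation without a nucleophilic catalyst transfers the angeloyl group to hindered secondary alcohols with C4–O intact and avoids the addition–elimination pathway that turns angelates into tiglates.

Step 8
Reactants: 16 angelate
Product: 17 (4S,5R)-4-angeloyloxy-2-[(tert-butyldimethylsilyloxy)methyl]-5-isopropylcyclohex-2-en-1-one
Conditions: CrO3, 3,5-dimethylpyrazole, CH2Cl2, −20 °C
Reagents that add atoms: chromium trioxide, O=[Cr](=O)=O
Why: Allylic oxidation with the CrO3·3,5-dimethylpyrazole complex turns a ring allylic methylene into the enone carbonyl; C1H2 is the only allylic site neither deactivated by an acyloxy group or an electron-poor alkene (C4–H, angelate methyls) nor screened by the bulky silyl ether (C7H2), and oxygen delivery at C1 rather than C3 is favoured because C3 adjoins the substituted C4.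

Step 9
Reactants: 17 enone
Product: 19 (4R,5S,6S)-4-angeloyloxy-2-[(tert-butyldimethylsilyloxy)methyl]-6-hydroxy-5-isopropylcyclohex-2-en-1-one (O6 trans to isopropyl), via potassium dienolate 18 (not isolated)
Conditions: KN(SiMe3)2 (1.05 equiv), THF, −78 °C; 3-phenyl-2-(phenylsulfonyl)oxaziridine, −78 °C; AcOH quench
Reagents that add atoms: 3-phenyl-2-(phenylsulfonyl)oxaziridine, O=S(=O)(c1ccccc1)N1OC1c1ccccc1; potassium bis(trimethylsilyl)amide, C[Si](C)(C)[N-][Si](C)(C)C.[K+] (its potassium appears only in intermediate 18)
Why: Davis hydroxylation of the kinetic cross-conjugated α′-enolate: the hindered amide removes a C6 proton at −78 °C, and the N-sulfonyloxaziridine transfers oxygen to the enolate face opposite both the C5 isopropyl and the C4 angelate, which sets C6.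

Step 10
Reactants: 14 angelic acid
Product: 20 (Z)-2-methylbut-2-en-1-ol
Conditions: LiAlH4, Et2O, 0 °C → rt
Reagents that add atoms: none
Why: Hydride reduction of the carboxylic acid with LiAlH4 proceeds in the 1,2-mode and leaves the Z-trisubstituted double bond in place.

Step 11
Reactants: 20 (Z)-2-methylbut-2-en-1-ol
Product: 21 [(2S,3R)-2,3-dimethyloxiran-2-yl]methanol
Conditions: Ti(OiPr)4 (10 mol %), L-(+)-diethyl tartrate (12 mol %), tBuOOH, 4 Å MS, CH2Cl2, −20 °C
Reagents that add atoms: tert-butyl hydroperoxide, CC(C)(C)OO
Why: Katsuki–Sharpless asymmetric epoxidation: with the L-(+)-tartrate ligand the titanium-bound peroxide reaches the alkene face that gives the 2S,3R epoxide, and the cis relation of the C3 methyl group and CH2OH is inherited from the Z-alkene by syn addition.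

Step 12
Reactants: 21 epoxy alcohol
Product: 23 (2R,3R)-2,3-dimethyloxirane-2-carboxylic acid [(2R,3R)-epoxyangelic acid], via epoxy aldehyde 22 (not isolated)
Conditions: RuCl3·xH2O (2 mol %), NaIO4 (3 equiv), MeCN–EtOAc–H2O, 0 °C → rt
Reagents that add atoms: water, O
Why: RuO4-catalysed oxidation (RuCl3/NaIO4) takes primary epoxy alcohols through the aldehyde hydrate to glycidic acids without opening the oxirane, and the change of the C2 descriptor from S to R reflects only the higher priority of the carboxyl group.

Step 13
Reactants: 19 hydroxy ketone; 23 (2R,3R)-epoxyangelic acid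
Product: 25 (4R,5R,6S)-4-angeloyloxy-2-[(tert-butyldimethylsilyloxy)methyl]-6-[(2R,3R)-2,3-dimethyloxirane-2-carbonyloxy]-5-isopropylcyclohex-2-en-1-one, via epoxyangelic 2,4,6-trichlorobenzoic anhydride 24 (not isolated)
Conditions: 23, 2,4,6-Cl3C6H2COCl, Et3N, toluene, rt; then 19, DMAP, rt
Reagents that add atoms: 2,4,6-trichlorobenzoyl chloride, O=C(Cl)c1c(Cl)cc(Cl)cc1Cl (its atoms appear only in intermediate 24)
Why: Yamaguchi esterification with DMAP couples the α-quaternary acid, which has no α-hydrogen to epimerise, to the only free hydroxyl group without breaking C6–O, and the trans C5/C6 arrangement is expected to be the more stable one as well.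

Step 14
Reactants: 25 silyl-protected diester
Product: 26 target, (4R,5R,6S)-4-angeloyloxy-6-[(2R,3R)-2,3-dimethyloxirane-2-carbonyloxy]-2-(hydroxymethyl)-5-isopropylcyclohex-2-en-1-one
Conditions: HF·pyridine, pyridine, THF, 0 °C → rt
Reagents that add atoms: none
Why: Fluoride-induced cleavage of the primary silyl ether under buffered, weakly acidic conditions spares both esters, the glycidic epoxide and the base-sensitive γ-acyloxy enone.

**Compound list**

1 | isovaleraldehyde | CC(C)CC=O | starting material
2 | methyl vinyl ketone | CC(=O)C=C | starting material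
3 | (2R)-2-isopropyl-5-oxohexanal | O=C[C@@H](C(C)C)CCC(C)=O | intermediate
4 | (4R)-3-hydroxy-4-isopropylcyclohexan-1-one (aldol adduct, C3 epimers) | O=C1CC(O)[C@@H](C(C)C)CC1 | intermediate
5 | (R)-cryptone | O=C1C=C[C@@H](C(C)C)CC1 | intermediate
6 | methyltriphenylphosphonium bromide | C[P+](c1ccccc1)(c1ccccc1)c1ccccc1.[Br-] | starting material
7 | methylenetriphenylphosphorane | C=P(c1ccccc1)(c1ccccc1)c1ccccc1 | intermediate
8 | (R)-β-phellandrene | C=C1C=C[C@@H](C(C)C)CC1 | intermediate
9 | acetic acid | CC(=O)O | starting material
10 | (η3-allyl)PdCl complex over C2–C3–C4, C7H2OAc on C2, Pd trans to isopropyl (drawn as its C4 σ-form) | Cl[Pd][C@H]1C=C(COC(C)=O)CC[C@@H]1C(C)C | intermediate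
11 | [(3S,4R)-3-acetoxy-4-isopropylcyclohex-1-en-1-yl]methyl acetate | CC(=O)O[C@@H]1C=C(COC(C)=O)CC[C@@H]1C(C)C | intermediate
12 | (1S,6R)-3-(hydroxymethyl)-6-isopropylcyclohex-2-en-1-ol | O[C@@H]1C=C(CO)CC[C@@H]1C(C)C | intermediate
13 | (1S,6R)-3-[(tert-butyldimethylsilyloxy)methyl]-6-isopropylcyclohex-2-en-1-ol | O[C@@H]1C=C(CO[Si](C)(C)C(C)(C)C)CC[C@@H]1C(C)C | intermediate
14 | angelic acid | C/C=C(/C)C(=O)O | starting material
15 | angelic 2,4,6-trichlorobenzoic anhydride | C/C=C(/C)C(=O)OC(=O)c1c(Cl)cc(Cl)cc1Cl | intermediate
16 | (1S,6R)-3-[(tert-butyldimethylsilyloxy)methyl]-6-isopropylcyclohex-2-en-1-yl angelate | C/C=C(/C)C(=O)O[C@@H]1C=C(CO[Si](C)(C)C(C)(C)C)CC[C@@H]1C(C)C | intermediate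
17 | (4S,5R)-4-angeloyloxy-2-[(tert-butyldimethylsilyloxy)methyl]-5-isopropylcyclohex-2-en-1-one | C/C=C(/C)C(=O)O[C@@H]1C=C(CO[Si](C)(C)C(C)(C)C)C(=O)C[C@@H]1C(C)C | intermediate
18 | potassium C1,C6-dienolate of 17 (C4 and C5 as in 17) | C/C=C(/C)C(=O)O[C@@H]1C=C(CO[Si](C)(C)C(C)(C)C)C([O-])=C[C@@H]1C(C)C.[K+] | intermediate
19 | (4R,5S,6S)-4-angeloyloxy-2-[(tert-butyldimethylsilyloxy)methyl]-6-hydroxy-5-isopropylcyclohex-2-en-1-one | C/C=C(/C)C(=O)O[C@@H]1C=C(CO[Si](C)(C)C(C)(C)C)C(=O)[C@@H](O)[C@@H]1C(C)C | intermediate
20 | (Z)-2-methylbut-2-en-1-ol | C/C=C(/C)CO | intermediate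
21 | [(2S,3R)-2,3-dimethyloxiran-2-yl]methanol | OC[C@]1(C)O[C@@H]1C | intermediate
22 | (2R,3R)-2,3-dimethyloxirane-2-carbaldehyde | O=C[C@]1(C)O[C@@H]1C | intermediate
23 | (2R,3R)-2,3-dimethyloxirane-2-carboxylic acid | OC(=O)[C@]1(C)O[C@@H]1C | intermediate
24 | (2R,3R)-epoxyangelic 2,4,6-trichlorobenzoic anhydride | O=C(OC(=O)[C@]1(C)O[C@@H]1C)c1c(Cl)cc(Cl)cc1Cl | intermediate
25 | O7-TBS ether of the target (4R,5R,6S,2′R,3′R) | C/C=C(/C)C(=O)O[C@@H]1C=C(CO[Si](C)(C)C(C)(C)C)C(=O)[C@@H](OC(=O)[C@]2(C)O[C@@H]2C)[C@@H]1C(C)C | intermediate
26 | CNP0293054.1 (4R,5R,6S,2′R,3′R) | C/C=C(/C)C(=O)O[C@@H]1C=C(CO)C(=O)[C@@H](OC(=O)[C@]2(C)O[C@@H]2C)[C@@H]1C(C)C | target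

**Step count and risks**

Total steps: 14. Longest linear sequence: 11 steps (steps 1–9, 13 and 14). The epoxy acid branch (steps 10–12) is convergent.

Steps most likely to fail:

**Step 4.** Facial control may erode in two ways. Palladium may also bind on the isopropyl face, or acetate may migrate from the metal despite the chloride. Either would scramble C4. Dehydrogenation of the diene toward the arene would consume material.

The fallback sets out from 8 and returns at 16, and it fixes C4 by SN2 inversion instead of by the metal. Diene 8 is diacetoxylated with Pd(OAc)2, p-benzoquinone and LiOAc in AcOH without any chloride. Palladium-bound acetate then migrates to C4 on the metal face and gives the trans-diacetate F1. Methanolysis (K2CO3, MeOH) gives the trans-diol F2, and TBSCl/imidazole gives the primary silyl ether F3. A Mitsunobu reaction of F3 with angelic acid 14 (PPh3, DIAD, toluene, 0 °C) inverts C4 and delivers 16 directly. The fully substituted C2 disfavours the SN2′ mode. The same operations would also recycle trans material separated from a mixture.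

**Step 8.** Three processes could interfere: hydrogen abstraction at C7 next to the silyl ether, oxygen delivery at C3 with allylic transposition, or stalling on an alkene deactivated by two allylic oxygens.

The fallback sets out from 16 and returns at 17. It replaces the one-step oxidation by a closed-shell ene/[2,3]-sigmatropic sequence that cannot transpose the alkene. SeO2 (0.5 equiv) and tBuOOH in CH2Cl2 should oxidise the ring methylene at the more substituted alkene terminus to the C1 allylic alcohol F4. Dess–Martin periodinane (NaHCO3, CH2Cl2) then oxidises F4 to 17.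

**Step 9.** Several processes could interfere: loss of angelic acid from the dienolate with aromatisation, competing γ-deprotonation at C4, base-induced isomerisation of the angelate, or addition of the enolate to the sulfonimine by-product.

The fallback sets out from 17 and returns at 19, and it is a Rubottom sequence with no strong base and no metal enolate. Soft enolisation (TMSOTf with excess Et3N, CH2Cl2, −78 → −40 °C) gives the trimethylsilyl dienol ether F5. Dimethyldioxirane in acetone at −40 °C oxidises the enol ether bond on the face opposite isopropyl and angelate under neutral conditions and, after silyl shift, gives the α-silyloxy ketone F6. Citric acid in MeOH at 0 °C then cleaves the trimethylsilyl ether, leaves the primary TBS ether in place, and gives 19.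

**Further compounds**

F1 | step 4 | [(3R,4R)-3-acetoxy-4-isopropylcyclohex-1-en-1-yl]methyl acetate (trans-diacetate) | CC(=O)O[C@H]1C=C(COC(C)=O)CC[C@@H]1C(C)C
F2 | step 4 | (1R,6R)-3-(hydroxymethyl)-6-isopropylcyclohex-2-en-1-ol (trans-diol) | O[C@H]1C=C(CO)CC[C@@H]1C(C)C
F3 | step 4 | (1R,6R)-3-[(tert-butyldimethylsilyloxy)methyl]-6-isopropylcyclohex-2-en-1-ol | O[C@H]1C=C(CO[Si](C)(C)C(C)(C)C)CC[C@@H]1C(C)C
F4 | step 8 | C1 allylic alcohol of 16 (either C1 epimer, centre erased on oxidation) | C/C=C(/C)C(=O)O[C@@H]1C=C(CO[Si](C)(C)C(C)(C)C)C(O)C[C@@H]1C(C)C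
F5 | step 9 | trimethylsilyl dienol ether of 17 | C/C=C(/C)C(=O)O[C@@H]1C=C(CO[Si](C)(C)C(C)(C)C)C(O[Si](C)(C)C)=C[C@@H]1C(C)C
F6 | step 9 | O6-trimethylsilyl ether of 19 | C/C=C(/C)C(=O)O[C@@H]1C=C(CO[Si](C)(C)C(C)(C)C)C(=O)[C@@H](O[Si](C)(C)C)[C@@H]1C(C)C
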